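## Retrosynthetic overview

1. The target comes from one global LiBH4 reduction of a fully assembled tetramer carrying two N-acyl camphorsultams, one methyl ester and one aryl pivalate.
2. Ring order: tetrahydrofuran first, then the ring B/C dihydrobenzofuran, then the ring C/D dihydrobenzofuran (endwise growth at the phenolic chain end, as in lignan biosynthesis).
3. Each dihydrobenzofuran is made by Ag2O-mediated oxidative 8–5 radical cross-coupling of a feruloyl camphorsultam with the chain-end phenol. The quinone methide is closed by the phenol oxygen (trans), and antipodal sultams give the opposite absolute configurations of the two rings.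
4. The tetrahydrofuran is closed through the O9'–C7 bond at the ketone level (α-aroyl lactone to 4,5-dihydrofuran ester) and then hydrogenated syn, anti to the benzyl group. Quinone-methide closure would give the 7,8-trans ring, whereas the target is all-cis.
5. C8' is set by Evans alkylation of a dihydroferuloyl oxazolidinone with tert-butyl bromoacetate.

Assumption: the N-feruloyl (2R)-bornane-10,2-sultam reacts at its Cα-Re face (Oppolzer's model for non-chelated N-enoyl sultams) and its antipode at Cα-Si; if experiment shows the reverse, the two sultams exchange places and nothing else changes.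

## Route

Step 1
Reactants: 1 3-(4-hydroxy-3-methoxyphenyl)propanoic acid (dihydroferulic acid); 2 (4S)-4-benzyl-1,3-oxazolidin-2-one
Product: 4 (4S)-4-benzyl-3-{3-[3-methoxy-4-(pivaloyloxy)phenyl]propanoyl}-1,3-oxazolidin-2-one, via mixed anhydride 3 (not isolated)
Conditions: PivCl (2.3 equiv), Et3N (3.5 equiv), THF, −20 → 0 °C; then LiCl (1.1 equiv), 2, rt
Reagents that add atoms: pivaloyl chloride, CC(C)(C)C(Cl)=O
Why: One-pot mixed-anhydride N-acylation of an Evans oxazolidinone, in which the excess PivCl also caps the phenol as the pivalate that later keeps ring A' out of the oxidative couplings; no stereocentre is formed.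

Step 2
Reactants: 4 (imide from step 1); 5 tert-butyl bromoacetate
Product: 6 tert-butyl (3R)-4-[(4S)-4-benzyl-2-oxo-1,3-oxazolidin-3-yl]-3-{[3-methoxy-4-(pivaloyloxy)phenyl]methyl}-4-oxobutanoate
Conditions: NaN(SiMe3)2 (1.1 equiv), THF, −78 °C; then 5, −78 → −40 °C
Reagents that add atoms: none
Why: Evans asymmetric alkylation: the chelated Z-sodium enolate is alkylated on the face opposite the 4-benzyl group, which sets the future C8' as R (dr above 95:5 expected).

Step 3
Reactants: 6 (alkylated imide)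
Product: 8 (4R)-4-{[3-methoxy-4-(pivaloyloxy)phenyl]methyl}oxolan-2-one, via hydroxy ester 7 (not isolated)
Conditions: NaBH4, THF/H2O (4:1), 0 °C → rt; then TFA, CH2Cl2, rt
Reagents that add atoms: none
Why: Chemoselective borohydride reduction of the imide carbonyl (auxiliary released intact, tert-butyl ester and hindered aryl pivalate untouched) followed by acid-mediated loss of the tert-butyl group and lactonisation; the stereocentre is not involved.

Step 4
Reactants: 8 (lactone); 9 4-(benzyloxy)-3-methoxybenzoic acid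
Product: 11 (3S,4R)-3-[4-(benzyloxy)-3-methoxybenzoyl]-4-{[3-methoxy-4-(pivaloyloxy)phenyl]methyl}oxolan-2-one, via acyl imidazole 10 (not isolated)
Conditions: 9, CDI, THF, rt; separately 8, LiN(SiMe3)2 (2.1 equiv), THF, −78 °C, then the solution of 10, −78 → 0 °C; 1 M HCl quench
Reagents that add atoms: none
Why: Crossed Claisen C-acylation of the lactone lithium enolate with an acyl imidazole, driven by deprotonation of the β-keto lactone by the second equivalent of base; the aroyl group enters trans to the benzyl group, but this centre becomes sp2 in the next step.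

Step 5
Reactants: 11 (α-aroyl lactone)
Product: 13 methyl (4R)-2-[4-(benzyloxy)-3-methoxyphenyl]-4-{[3-methoxy-4-(pivaloyloxy)phenyl]methyl}-4,5-dihydrofuran-3-carboxylate, via hydroxy keto ester 12 (not isolated)
Conditions: HCl (1.25 M in MeOH), 45 °C
Reagents that add atoms: methanol, CO
Why: The classical 2-acylbutyrolactone to 4,5-dihydrofuran-3-carboxylate rearrangement (acid-catalysed methanolysis, then cyclodehydration of the freed primary alcohol onto the aryl ketone) makes the same O9'–C7 bond that quinone-methide trapping makes in lignan biosynthesis, but leaves C7 and C8 sp2 so that their configuration can still be chosen.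

Step 6
Reactants: 13 (dihydrofuran ester)
Product: 14 methyl (2R,3S,4R)-2-(4-hydroxy-3-methoxyphenyl)-4-{[3-methoxy-4-(pivaloyloxy)phenyl]methyl}oxolane-3-carboxylate
Conditions: H2 (3 bar), Pd/C (10 wt%), EtOAc/MeOH, rt
Reagents that add atoms: none
Why: Heterogeneous catalytic hydrogenation adds H2 syn to the tetrasubstituted enol ether from the face opposite the C4 benzyl group, which puts aryl, ester and benzyl all cis (2R,3S,4R), and the same catalyst hydrogenolyses the benzyl ether to free the ring B phenol.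

Step 7
Reactants: 15 (E)-3-(4-acetoxy-3-methoxyphenyl)prop-2-enoic acid (4-O-acetylferulic acid)
Product: 16 (E)-3-(4-acetoxy-3-methoxyphenyl)prop-2-enoyl chloride
Conditions: (COCl)2 (1.3 equiv), cat. DMF, CH2Cl2, 0 °C → rt; evaporate, strip with toluene; crude solid stored under argon and used in two portions
Reagents that add atoms: oxalyl chloride, O=C(Cl)C(Cl)=O
Why: DMF-catalysed (Vilsmeier-type) conversion of the carboxylic acid to the acid chloride, which leaves the aryl acetate and the E alkene untouched and forms no stereocentre; one batch supplies both sultam acylations.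

Step 8
Reactants: 16 (acid chloride); 17 (1S)-(−)-2,10-camphorsultam [(2R)-bornane-10,2-sultam]
Product: 19 (2E)-3-(4-hydroxy-3-methoxyphenyl)-1-[(2R)-bornane-10,2-sultam-N-yl]prop-2-en-1-one, via acetate 18 (not isolated)
Conditions: 17, NaH (1.05 equiv), THF, 0 °C; then 16, 0 °C → rt; then pyrrolidine (2 equiv), 0 °C
Reagents that add atoms: none
Why: Oppolzer N-acylation of the sultam sodium salt with the acid chloride, then chemoselective aminolysis of the aryl acetate by pyrrolidine in the same flask; the E alkene is kept and no stereocentre is formed.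

Step 9
Reactants: 14 (all-cis tetrahydrofuran phenol); 19 (feruloyl (2R)-sultam)
Product: 21 methyl (2R,3S,4R)-2-{(2R,3R)-2-(4-hydroxy-3-methoxyphenyl)-7-methoxy-3-{[(2R)-bornane-10,2-sultam-N-yl]carbonyl}-2,3-dihydro-1-benzofuran-5-yl}-4-{[3-methoxy-4-(pivaloyloxy)phenyl]methyl}oxolane-3-carboxylate, via quinone methide 20 (not isolated)
Conditions: Ag2O (1.2 equiv), 19 (1.3 equiv, added over 6 h), CH2Cl2/acetone (4:1), 4 Å sieves, dark, rt; stop at about 60% conversion of 14 and recycle
Reagents that add atoms: none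
Why: Proposed new method: Ag2O oxidises both phenols to phenoxyl radicals, and the feruloyl radical (kept dilute by slow addition) couples through C8 with C5 of the ring B radical, the sultam exposing its Cα-Re face so that C8 forms as S; re-aromatisation of ring B gives quinone methide 20, which the adjacent phenol oxygen closes by 5-exo oxa-Michael addition to the trans (2R,3R) dihydrobenzofuran; the closest known reaction type is the Ag2O- or peroxidase-mediated 8–5 dehydrodimerisation of feruloyl camphorsultams and ferulate esters, extended here to a cross-coupling.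

Step 10
Reactants: 16 (acid chloride, second portion); 22 (1R)-(+)-2,10-camphorsultam [(2S)-bornane-10,2-sultam]
Product: 24 (2E)-3-(4-hydroxy-3-methoxyphenyl)-1-[(2S)-bornane-10,2-sultam-N-yl]prop-2-en-1-one, via acetate 23 (not isolated)
Conditions: 22, NaH (1.05 equiv), THF, 0 °C; then 16, 0 °C → rt; then pyrrolidine (2 equiv), 0 °C
Reagents that add atoms: none
Why: Same Oppolzer N-acylation and in-flask aryl acetate aminolysis as in step 8, with the antipodal sultam.

Step 11
Reactants: 21 (trimer phenol); 24 (feruloyl (2S)-sultam)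
Product: 26 methyl (2R,3S,4R)-2-{(2R,3R)-2-[(2S,3S)-2-(4-hydroxy-3-methoxyphenyl)-7-methoxy-3-{[(2S)-bornane-10,2-sultam-N-yl]carbonyl}-2,3-dihydro-1-benzofuran-5-yl]-7-methoxy-3-{[(2R)-bornane-10,2-sultam-N-yl]carbonyl}-2,3-dihydro-1-benzofuran-5-yl}-4-{[3-methoxy-4-(pivaloyloxy)phenyl]methyl}oxolane-3-carboxylate, via quinone methide 25 (not isolated)
Conditions: Ag2O (1.2 equiv), 24 (1.3 equiv, added over 6 h), CH2Cl2/acetone (4:1), 4 Å sieves, dark, rt; stop at about 60% conversion of 21 and recycle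
Reagents that add atoms: none
Why: Proposed new method: the same oxidative 8–5 radical cross-coupling and quinone-methide closure as in step 9, now on the only free phenol (ring C), with the (2S)-sultam exposing the Cα-Si face so that the new trans dihydrobenzofuran has the opposite (2S,3S) configuration; the closest known reaction type is again the Ag2O-mediated 8–5 dehydrodimerisation of feruloyl camphorsultams.

Step 12
Reactants: 26 (bis-sultam tetramer)
Product: 27 target, 4-{[(3R,4R,5R)-5-{(2R,3S)-2-[(2S,3R)-2-(4-hydroxy-3-methoxyphenyl)-3-(hydroxymethyl)-7-methoxy-2,3-dihydro-1-benzofuran-5-yl]-3-(hydroxymethyl)-7-methoxy-2,3-dihydro-1-benzofuran-5-yl}-4-(hydroxymethyl)oxolan-3-yl]methyl}-2-methoxyphenol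
Conditions: LiBH4 (12 equiv), THF/MeOH (10:1), 0 °C → rt
Reagents that add atoms: none
Why: Borohydride reductive cleavage of both N-acyl sultams to primary alcohols (auxiliaries recovered), reduction of the methyl ester and reductive removal of the aryl pivalate in one operation under non-acidic, weakly basic conditions that leave all seven stereocentres untouched.

## Compound list

1 | 3-(4-hydroxy-3-methoxyphenyl)propanoic acid | COc1cc(CCC(=O)O)ccc1O | starting material
2 | (4S)-4-benzyl-1,3-oxazolidin-2-one | O=C1N[C@@H](Cc2ccccc2)CO1 | starting material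
3 | 3-[3-methoxy-4-(pivaloyloxy)phenyl]propanoic pivalic anhydride | COc1cc(CCC(=O)OC(=O)C(C)(C)C)ccc1OC(=O)C(C)(C)C | intermediate
4 | (4S)-4-benzyl-3-{3-[3-methoxy-4-(pivaloyloxy)phenyl]propanoyl}-1,3-oxazolidin-2-one | COc1cc(CCC(=O)N2C(=O)OC[C@@H]2Cc2ccccc2)ccc1OC(=O)C(C)(C)C | intermediate
5 | tert-butyl bromoacetate | CC(C)(C)OC(=O)CBr | starting material
6 | tert-butyl (3R)-4-[(4S)-4-benzyl-2-oxo-1,3-oxazolidin-3-yl]-3-{[3-methoxy-4-(pivaloyloxy)phenyl]methyl}-4-oxobutanoate | COc1cc(C[C@H](CC(=O)OC(C)(C)C)C(=O)N2C(=O)OC[C@@H]2Cc2ccccc2)ccc1OC(=O)C(C)(C)C | intermediate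
7 | tert-butyl (3R)-3-(hydroxymethyl)-4-[3-methoxy-4-(pivaloyloxy)phenyl]butanoate | COc1cc(C[C@@H](CO)CC(=O)OC(C)(C)C)ccc1OC(=O)C(C)(C)C | intermediate
8 | (4R)-4-{[3-methoxy-4-(pivaloyloxy)phenyl]methyl}oxolan-2-one | COc1cc(C[C@H]2COC(=O)C2)ccc1OC(=O)C(C)(C)C | intermediate
9 | 4-(benzyloxy)-3-methoxybenzoic acid | COc1cc(C(=O)O)ccc1OCc1ccccc1 | starting material
10 | [4-(benzyloxy)-3-methoxyphenyl](1H-imidazol-1-yl)methanone | COc1cc(C(=O)n2ccnc2)ccc1OCc1ccccc1 | intermediate
11 | (3S,4R)-3-[4-(benzyloxy)-3-methoxybenzoyl]-4-{[3-methoxy-4-(pivaloyloxy)phenyl]methyl}oxolan-2-one (trans; C3 labile, keto/enol mixture) | COc1cc(C[C@H]2COC(=O)[C@@H]2C(=O)c2ccc(OCc3ccccc3)c(OC)c2)ccc1OC(=O)C(C)(C)C | intermediate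
12 | methyl (3R)-2-[4-(benzyloxy)-3-methoxybenzoyl]-3-(hydroxymethyl)-4-[3-methoxy-4-(pivaloyloxy)phenyl]butanoate (C2 epimers) | COc1cc(C[C@@H](CO)C(C(=O)OC)C(=O)c2ccc(OCc3ccccc3)c(OC)c2)ccc1OC(=O)C(C)(C)C | intermediate
13 | methyl (4R)-2-[4-(benzyloxy)-3-methoxyphenyl]-4-{[3-methoxy-4-(pivaloyloxy)phenyl]methyl}-4,5-dihydrofuran-3-carboxylate | COc1cc(C[C@H]2COC(c3ccc(OCc4ccccc4)c(OC)c3)=C2C(=O)OC)ccc1OC(=O)C(C)(C)C | intermediate
14 | methyl (2R,3S,4R)-2-(4-hydroxy-3-methoxyphenyl)-4-{[3-methoxy-4-(pivaloyloxy)phenyl]methyl}oxolane-3-carboxylate (all-cis) | COc1cc(C[C@H]2CO[C@@H](c3ccc(O)c(OC)c3)[C@H]2C(=O)OC)ccc1OC(=O)C(C)(C)C | intermediate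
15 | (E)-3-(4-acetoxy-3-methoxyphenyl)prop-2-enoic acid | COc1cc(/C=C/C(=O)O)ccc1OC(C)=O | starting material
16 | (E)-3-(4-acetoxy-3-methoxyphenyl)prop-2-enoyl chloride | COc1cc(/C=C/C(Cl)=O)ccc1OC(C)=O | intermediate
17 | (1S)-(−)-2,10-camphorsultam [(2R)-bornane-10,2-sultam] | CC1(C)[C@@H]2CC[C@]13CS(=O)(=O)N[C@@H]3C2 | starting material
18 | (2E)-3-(4-acetoxy-3-methoxyphenyl)-1-[(2R)-bornane-10,2-sultam-N-yl]prop-2-en-1-one | COc1cc(/C=C/C(=O)N2[C@@H]3C[C@H]4CC[C@]3(CS2(=O)=O)C4(C)C)ccc1OC(C)=O | intermediate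
19 | (2E)-3-(4-hydroxy-3-methoxyphenyl)-1-[(2R)-bornane-10,2-sultam-N-yl]prop-2-en-1-one | COc1cc(/C=C/C(=O)N2[C@@H]3C[C@H]4CC[C@]3(CS2(=O)=O)C4(C)C)ccc1O | intermediate
20 | quinone methide: methyl (2R,3S,4R)-2-{4-hydroxy-3-methoxy-5-[(1S)-2-(3-methoxy-4-oxocyclohexa-2,5-dien-1-ylidene)-1-{[(2R)-bornane-10,2-sultam-N-yl]carbonyl}ethyl]phenyl}-4-{[3-methoxy-4-(pivaloyloxy)phenyl]methyl}oxolane-3-carboxylate (exocyclic alkene geometry not defined) | COc1cc(C[C@H]2CO[C@@H](c3cc(OC)c(O)c(c3)[C@H](C=C3C=CC(=O)C(OC)=C3)C(=O)N4[C@@H]5C[C@H]6CC[C@]5(CS4(=O)=O)C6(C)C)[C@H]2C(=O)OC)ccc1OC(=O)C(C)(C)C | intermediate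
21 | methyl (2R,3S,4R)-2-{(2R,3R)-2-(4-hydroxy-3-methoxyphenyl)-7-methoxy-3-{[(2R)-bornane-10,2-sultam-N-yl]carbonyl}-2,3-dihydro-1-benzofuran-5-yl}-4-{[3-methoxy-4-(pivaloyloxy)phenyl]methyl}oxolane-3-carboxylate | COc1cc(C[C@H]2CO[C@@H](c3cc(OC)c4c(c3)[C@@H](C(=O)N5[C@@H]6C[C@H]7CC[C@]6(CS5(=O)=O)C7(C)C)[C@H](c3ccc(O)c(OC)c3)O4)[C@H]2C(=O)OC)ccc1OC(=O)C(C)(C)C | intermediate
22 | (1R)-(+)-2,10-camphorsultam [(2S)-bornane-10,2-sultam] | CC1(C)[C@H]2CC[C@@]13CS(=O)(=O)N[C@H]3C2 | starting material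
23 | (2E)-3-(4-acetoxy-3-methoxyphenyl)-1-[(2S)-bornane-10,2-sultam-N-yl]prop-2-en-1-one | COc1cc(/C=C/C(=O)N2[C@H]3C[C@@H]4CC[C@@]3(CS2(=O)=O)C4(C)C)ccc1OC(C)=O | intermediate
24 | (2E)-3-(4-hydroxy-3-methoxyphenyl)-1-[(2S)-bornane-10,2-sultam-N-yl]prop-2-en-1-one | COc1cc(/C=C/C(=O)N2[C@H]3C[C@@H]4CC[C@@]3(CS2(=O)=O)C4(C)C)ccc1O | intermediate
25 | quinone methide: compound 21 whose ring C carries, ortho to its phenol, the (1R)-2-(3-methoxy-4-oxocyclohexa-2,5-dien-1-ylidene)-1-{[(2S)-bornane-10,2-sultam-N-yl]carbonyl}ethyl group (exocyclic alkene geometry not defined) | COc1cc(C[C@H]2CO[C@@H](c3cc(OC)c4c(c3)[C@@H](C(=O)N5[C@@H]6C[C@H]7CC[C@]6(CS5(=O)=O)C7(C)C)[C@H](c3cc(OC)c(O)c(c3)[C@@H](C=C3C=CC(=O)C(OC)=C3)C(=O)N5[C@H]6C[C@@H]7CC[C@@]6(CS5(=O)=O)C7(C)C)O4)[C@H]2C(=O)OC)ccc1OC(=O)C(C)(C)C | intermediate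
26 | methyl (2R,3S,4R)-2-{(2R,3R)-2-[(2S,3S)-2-(4-hydroxy-3-methoxyphenyl)-7-methoxy-3-{[(2S)-bornane-10,2-sultam-N-yl]carbonyl}-2,3-dihydro-1-benzofuran-5-yl]-7-methoxy-3-{[(2R)-bornane-10,2-sultam-N-yl]carbonyl}-2,3-dihydro-1-benzofuran-5-yl}-4-{[3-methoxy-4-(pivaloyloxy)phenyl]methyl}oxolane-3-carboxylate | COc1cc(C[C@H]2CO[C@@H](c3cc(OC)c4c(c3)[C@@H](C(=O)N5[C@@H]6C[C@H]7CC[C@]6(CS5(=O)=O)C7(C)C)[C@H](c3cc(OC)c5c(c3)[C@H](C(=O)N6[C@H]7C[C@@H]8CC[C@@]7(CS6(=O)=O)C8(C)C)[C@@H](c3ccc(O)c(OC)c3)O5)O4)[C@H]2C(=O)OC)ccc1OC(=O)C(C)(C)C | intermediate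
27 | CNP0395728.1, 4-{[(3R,4R,5R)-5-{(2R,3S)-2-[(2S,3R)-2-(4-hydroxy-3-methoxyphenyl)-3-(hydroxymethyl)-7-methoxy-2,3-dihydro-1-benzofuran-5-yl]-3-(hydroxymethyl)-7-methoxy-2,3-dihydro-1-benzofuran-5-yl}-4-(hydroxymethyl)oxolan-3-yl]methyl}-2-methoxyphenol | COc1cc(C[C@H]2CO[C@@H](c3cc(OC)c4c(c3)[C@@H](CO)[C@H](c3cc(OC)c5c(c3)[C@H](CO)[C@@H](c3ccc(O)c(OC)c3)O5)O4)[C@H]2CO)ccc1O | target

## Step count and risks

Total step count: 12. Longest linear sequence: 9 (steps 1, 2, 3, 4, 5, 6, 9, 11, 12).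

The three steps most likely to fail:

Step 9. The cross-coupling competes with homo-dimerisation of 19, with 8–O–4 coupling, and with over-growth, because the new ring C phenol of 21 can couple again with 19 and would then carry the wrong sultam. The facial control has precedent only for the homo-dimerisation. The fallback sets out from 14 and comes back at 27. It gives up auxiliary control in this coupling: 14 is oxidised with Ag2O in CH2Cl2/acetone in the presence of cheap commercial ethyl (E)-ferulate (5 equiv) to the trans dihydrobenzofuran ethyl ester F1, formed as a near 1:1 pair of trans diastereomers because 14 is already enantiopure. The (2R,3R) isomer is separated by preparative HPLC and taken through the step 11 conditions with 24 to the mixed ester/sultam tetramer F2, which the step 12 conditions reduce to 27.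

Step 11. The risks are the same as in step 9, on a more precious substrate. The fallback sets out from 21 and comes back at 27. It replaces the radical coupling by a two-electron annulation in which cross-selectivity is fixed by a carbon–iodine bond. The free phenol of 21 is iodinated ortho to the hydroxyl (N-iodosuccinimide, cat. TsOH, MeCN, 0 °C) to the iodophenol F3. Commercial coniferyl alcohol is acetylated (Ac2O, pyridine) to coniferyl alcohol diacetate F4. A Larock-type oxyarylation of F4 with F3 (Pd(OAc)2 10 mol%, NaHCO3, Bu4NCl, DMF, 60 °C; phosphine-free so that the allylic acetate is not ionised) puts the aryl carbon on C8 and the phenol oxygen on the benzylic carbon through the π-benzyl palladium intermediate and gives the diacetate tetramer F5 as two trans diastereomers. After HPLC separation, the (2S,3R) isomer is reduced under the step 12 conditions, which also cleave the acetates, to 27.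

Step 6. The tetrasubstituted push–pull alkene may hydrogenate slowly, the benzylic C2–O bond may be hydrogenolysed once the phenol is free, and the facial selectivity rests on one neighbouring substituent. The fallback sets out from 13 and comes back at 14. It replaces syn hydrogenation by a stepwise polar reduction. Conjugate hydride addition with LiBH(s-Bu)3 (THF, −78 °C) delivers hydride to C2 anti to the benzyl group. Kinetic protonation of the resulting ester enolate with 2,6-di-tert-butylphenol from the face opposite both flanking substituents gives the all-cis benzyl ether F6. Debenzylation is then only a short hydrogenolysis (H2 1 atm, Pd/C, EtOAc, 30 min) and gives 14.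

Further compounds
F1 | step 9 | methyl (2R,3S,4R)-2-{(2R,3R)-3-(ethoxycarbonyl)-2-(4-hydroxy-3-methoxyphenyl)-7-methoxy-2,3-dihydro-1-benzofuran-5-yl}-4-{[3-methoxy-4-(pivaloyloxy)phenyl]methyl}oxolane-3-carboxylate | COc1cc(C[C@H]2CO[C@@H](c3cc(OC)c4c(c3)[C@@H](C(=O)OCC)[C@H](c3ccc(O)c(OC)c3)O4)[C@H]2C(=O)OC)ccc1OC(=O)C(C)(C)C
F2 | step 9 | compound 26 with an ethoxycarbonyl group in place of the (2R)-sultam carbonyl on the ring B/C dihydrobenzofuran | COc1cc(C[C@H]2CO[C@@H](c3cc(OC)c4c(c3)[C@@H](C(=O)OCC)[C@H](c3cc(OC)c5c(c3)[C@H](C(=O)N6[C@H]7C[C@@H]8CC[C@@]7(CS6(=O)=O)C8(C)C)[C@@H](c3ccc(O)c(OC)c3)O5)O4)[C@H]2C(=O)OC)ccc1OC(=O)C(C)(C)C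
F3 | step 11 | compound 21 with iodine on ring C ortho to the phenolic hydroxyl (4-hydroxy-3-iodo-5-methoxyphenyl at C2 of the dihydrobenzofuran) | COc1cc(C[C@H]2CO[C@@H](c3cc(OC)c4c(c3)[C@@H](C(=O)N5[C@@H]6C[C@H]7CC[C@]6(CS5(=O)=O)C7(C)C)[C@H](c3cc(I)c(O)c(OC)c3)O4)[C@H]2C(=O)OC)ccc1OC(=O)C(C)(C)C
F4 | step 11 | (E)-3-(4-acetoxy-3-methoxyphenyl)prop-2-en-1-yl acetate (coniferyl alcohol diacetate) | COc1cc(/C=C/COC(C)=O)ccc1OC(C)=O
F5 | step 11 | methyl (2R,3S,4R)-2-{(2R,3R)-2-[(2S,3R)-3-(acetoxymethyl)-2-(4-acetoxy-3-methoxyphenyl)-7-methoxy-2,3-dihydro-1-benzofuran-5-yl]-7-methoxy-3-{[(2R)-bornane-10,2-sultam-N-yl]carbonyl}-2,3-dihydro-1-benzofuran-5-yl}-4-{[3-methoxy-4-(pivaloyloxy)phenyl]methyl}oxolane-3-carboxylate | COc1cc(C[C@H]2CO[C@@H](c3cc(OC)c4c(c3)[C@@H](C(=O)N5[C@@H]6C[C@H]7CC[C@]6(CS5(=O)=O)C7(C)C)[C@H](c3cc(OC)c5c(c3)[C@H](COC(C)=O)[C@@H](c3ccc(OC(C)=O)c(OC)c3)O5)O4)[C@H]2C(=O)OC)ccc1OC(=O)C(C)(C)C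
F6 | step 6 | methyl (2R,3S,4R)-2-[4-(benzyloxy)-3-methoxyphenyl]-4-{[3-methoxy-4-(pivaloyloxy)phenyl]methyl}oxolane-3-carboxylate | COc1cc(C[C@H]2CO[C@@H](c3ccc(OCc4ccccc4)c(OC)c3)[C@H]2C(=O)OC)ccc1OC(=O)C(C)(C)C
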